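**Strategy.** The γ-lactone is cut at C3–C2 (α-CH2 to carbonyl carbon) and O1–C5 (ring oxygen to the methyl-bearing quaternary carbon), so that carbonyl carbon and ring oxygen arrive together as CO2. The key step exploits the vicinal C–O pair at lactone C5 and oxolane C2, a masked trans-epoxide: its precursor, an open-chain (2R,3R)-3-methyl-3-vinyloxirane with a geraniol-type tail, is hydroborated at the vinyl group, the alkylborane is carboxylated with CO2 under copper catalysis, and the new carboxyl group opens the epoxide at its tertiary carbon with inversion. One pot makes both lactone bonds and fixes two stereocentres; the oxolane is closed next and the furyl side chain joined last.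

Key step: step 5

Remark on the chemistry: the D-fructose-derived Shi ketone is assumed to deliver oxygen to the trisubstituted C6=C7 olefin of 3 with the same facial sense as for trans-stilbene (R,R-oxirane); the enantiomeric ketone would be used if the opposite sense were found.

**Step 1**
Reactants: 1 geranyl acetate
Product: 2 (2E,6E)-3,7-dimethyl-8-oxoocta-2,6-dien-1-yl acetate
Conditions: SeO2 (1.2 equiv), 95% EtOH, reflux
Reagents that add atoms: selenium dioxide O=[Se]=O
Why: Riley allylic oxidation (ene reaction then [2,3]-sigmatropic shift) should attack only the (E)-methyl group of the electron-rich C6=C7 olefin, the C2=C3 olefin being deactivated by the allylic acetate, and with stoichiometric SeO2 in hot ethanol should carry on to the (E)-enal.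

**Step 2**
Reactants: 2 (2E,6E)-3,7-dimethyl-8-oxoocta-2,6-dien-1-yl acetate
Product: 3 (2E,6E)-3,7-dimethylnona-2,6,8-trien-1-yl acetate
Conditions: Ph3PCH3Br (1.3 equiv), KHMDS (1.2 equiv), THF, −78 °C to 0 °C
Reagents that add atoms: methyltriphenylphosphonium bromide C[P+](c1ccccc1)(c1ccccc1)c1ccccc1.[Br-]
Why: Wittig methylenation of the enal with a small excess of pre-formed ylide at low temperature should give the 1,3-diene without touching the acetate or the geometry of the two trisubstituted olefins.

**Step 3**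
Reactants: 3 (2E,6E)-3,7-dimethylnona-2,6,8-trien-1-yl acetate
Product: 4 (2E)-5-[(2R,3R)-3-ethenyl-3-methyloxiran-2-yl]-3-methylpent-2-en-1-yl acetate
Conditions: D-fructose-derived Shi ketone (0.3 equiv), Oxone, K2CO3, Bu4NHSO4 (cat.), Na2B4O7/Na2EDTA buffer (pH 10.5), MeCN/CH2(OMe)2, −10 to 0 °C
Reagents that add atoms: Oxone (potassium peroxymonosulfate) [K+].[O-]S(=O)(=O)OO
Why: Shi asymmetric epoxidation should occur at the most electron-rich olefin, the trisubstituted C6=C7 bond of the diene (the vinyl terminus, the acetate-deactivated C2=C3 bond and the vinyl epoxide product react more slowly), and the spiro transition state of the chiral dioxirane sets both oxirane carbons as (R), which later become lactone C5 and oxolane C2.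

**Step 4**
Reactants: 4 (2E)-5-[(2R,3R)-3-ethenyl-3-methyloxiran-2-yl]-3-methylpent-2-en-1-yl acetate
Product: 5 (2E)-5-[(2R,3R)-3-ethenyl-3-methyloxiran-2-yl]-3-methylpent-2-en-1-ol
Conditions: K2CO3 (0.2 equiv), MeOH, 0 °C
Reagents that add atoms: none
Why: Base-catalysed transesterification should remove the acetate under conditions too mild to open the trisubstituted vinyl epoxide, and no stereocentre is affected.

**Step 5**
Reactants: 5 (2E)-5-[(2R,3R)-3-ethenyl-3-methyloxiran-2-yl]-3-methylpent-2-en-1-ol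
Product: 8 (5S)-5-[(1R,4E)-1,6-dihydroxy-4-methylhex-4-en-1-yl]-5-methyloxolan-2-one, via B-alkyl-9-BBN adduct 6 (not isolated), via epoxy acid 7 (not isolated)
Conditions: 9-BBN-H (2.2 equiv), THF, 0 °C to rt; then (IPr)CuCl (5 mol%; IPr = 1,3-bis(2,6-diisopropylphenyl)imidazol-2-ylidene), MeOLi (3 equiv), CO2 (1 atm), THF, 70 °C; then 1 M HCl to pH 2, THF/H2O, 0 °C to rt
Reagents that add atoms: carbon dioxide O=C=O
Why: 9-BBN should add anti-Markovnikov to the only monosubstituted olefin (its bulk spares the trisubstituted C2=C3 bond and the hydroxyl is masked in situ as its borinate), placing boron on the terminal carbon that becomes lactone C3. Methoxide then forms the borate, the alkyl group passes to copper and CO2 inserts into the Cu–C bond to make the C3–C2 bond, which is the known copper-catalysed carboxylation of B-alkyl-9-BBN compounds (formal anti-Markovnikov hydrocarboxylation of a terminal alkene). On acidification the γ,δ-epoxy acid 7 should close the lactone ring by 5-exo-tet attack of the carboxyl oxygen on the tertiary oxirane carbon, the classical epoxy-acid lactonisation, which makes the O1–C5 bond. Because this opening is invertive, the (R)-oxirane carbon becomes the (S)-configured lactone C5, while the secondary oxirane carbon keeps its C–O bond and its (R)-configuration as the free carbinol, so both stereocentres are dictated by the epoxide of step 3. The step needs 5-exo opening at the more substituted carbon (favoured electronically and by ring size over 6-endo attack at the secondary carbon) and survival of the epoxide until the carboxylate is in place, which the fully substituted oxirane carbon next to the borylated chain (no 3-exo displacement by the borate) and the non-acidic carboxylation medium should secure.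

**Step 6**
Reactants: 8 (5S)-5-[(1R,4E)-1,6-dihydroxy-4-methylhex-4-en-1-yl]-5-methyloxolan-2-one
Product: 10 (5S)-5-[(2R,5R)-5-[(1S)-1,2-dihydroxyethyl]-5-methyloxolan-2-yl]-5-methyloxolan-2-one, via epoxy alcohol 9 (not isolated)
Conditions: Ti(OiPr)4 (0.2 equiv), L-(+)-diethyl tartrate (0.25 equiv), t-BuOOH (2 equiv, in decane), 4 Å molecular sieves, CH2Cl2, −20 °C; then CSA (0.1 equiv), CH2Cl2, 0 °C to rt
Reagents that add atoms: tert-butyl hydroperoxide CC(C)(C)OO
Why: Sharpless asymmetric epoxidation with L-(+)-tartrate should give the (2S,3S)-epoxy alcohol (as for geraniol), which the secondary hydroxyl opens by acid-catalysed 5-exo-tet attack at the tertiary carbon with inversion, closing the oxolane ring and setting its quaternary carbon as (R) with methyl cis to the lactone substituent.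

**Step 7**
Reactants: 10 (5S)-5-[(2R,5R)-5-[(1S)-1,2-dihydroxyethyl]-5-methyloxolan-2-yl]-5-methyloxolan-2-one
Product: 11 (2R,5R)-2-methyl-5-[(2S)-2-methyl-5-oxooxolan-2-yl]oxolane-2-carbaldehyde
Conditions: NaIO4 (1.5 equiv), THF/pH 7 buffer, 0 °C to rt
Reagents that add atoms: none
Why: Malaprade glycol cleavage of the terminal 1,2-diol should give the non-enolisable α-alkoxy aldehyde without touching the lactone or any stereocentre.

**Step 8**
Reactants: 11 (2R,5R)-2-methyl-5-[(2S)-2-methyl-5-oxooxolan-2-yl]oxolane-2-carbaldehyde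
Product: 12 (5S)-5-[(2R,5R)-5-ethynyl-5-methyloxolan-2-yl]-5-methyloxolan-2-one
Conditions: dimethyl (1-diazo-2-oxopropyl)phosphonate (1.5 equiv), K2CO3 (2 equiv), MeOH, 0 °C to rt; aqueous NH4Cl work-up
Reagents that add atoms: dimethyl (1-diazo-2-oxopropyl)phosphonate COP(=O)(OC)C(=[N+]=[N-])C(C)=O
Why: Ohira–Bestmann (Seyferth–Gilbert) homologation should convert the aldehyde into the terminal alkyne through the alkylidene carbene 1,2-shift, and the quaternary α-carbon cannot epimerise under the mild carbonate conditions.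

**Step 9**
Reactants: 13 3-bromofuran; 14 5-bromo-2-methylpent-2-ene
Product: 16 3-(4-methylpent-3-en-1-yl)furan (perillene), via homoprenyl Grignard reagent 15 (not isolated)
Conditions: Mg, THF, rt to 40 °C; then 13, NiCl2(dppp) (2 mol%), Et2O, 0 °C to reflux
Reagents that add atoms: none
Why: Kumada–Tamao–Corriu coupling of a primary alkyl Grignard reagent with 3-bromofuran under nickel–diphosphine catalysis is an established entry to 3-alkylfurans.

**Step 10**
Reactants: 16 3-(4-methylpent-3-en-1-yl)furan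
Product: 17 (2E)-5-(furan-3-yl)-2-methylpent-2-en-1-ol
Conditions: SeO2 (0.1 equiv), salicylic acid (0.1 equiv), t-BuOOH (2 equiv), CH2Cl2, 0 °C
Reagents that add atoms: tert-butyl hydroperoxide CC(C)(C)OO
Why: Catalytic Riley oxidation should hydroxylate the (E)-methyl group of the trisubstituted olefin by ene reaction and [2,3]-shift, giving the (E)-allylic alcohol at a temperature at which the 3-alkylfuran should survive.

**Step 11**
Reactants: 17 (2E)-5-(furan-3-yl)-2-methylpent-2-en-1-ol
Product: 19 3-[(3E)-5-chloro-4-methylpent-3-en-1-yl]furan, via allylic mesylate 18 (not isolated)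
Conditions: MsCl (1.2 equiv), 2,4,6-collidine (1.5 equiv), LiCl (3 equiv), DMF, 0 °C
Reagents that add atoms: lithium chloride [Li+].[Cl-]
Why: Mesylation followed by direct SN2 displacement with chloride at the primary allylic carbon should keep the (E)-olefin and avoid allylic transposition.

**Step 12**
Reactants: 12 (5S)-5-[(2R,5R)-5-ethynyl-5-methyloxolan-2-yl]-5-methyloxolan-2-one; 19 3-[(3E)-5-chloro-4-methylpent-3-en-1-yl]furan
Product: 21 (5S)-5-methyl-5-[(2R,5R)-5-methyl-5-[(1E,4E)-7-(furan-3-yl)-4-methylhepta-1,4-dien-1-yl]oxolan-2-yl]oxolan-2-one (CNP0387598.1), via alkenylzirconocene 20 (not isolated)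
Conditions: Cp2Zr(H)Cl (1.3 equiv), THF, 0 °C to rt; then 19 (1.2 equiv), Pd(PPh3)4 (5 mol%), THF, rt to 40 °C
Reagents that add atoms: none
Why: Syn hydrozirconation of the terminal alkyne should place zirconium on the terminal carbon to give the (E)-alkenylzirconocene, which in a Negishi-type palladium-catalysed alkenyl–allyl coupling should attack the unsubstituted terminus of the syn π-allyl complex with retention of both olefin geometries, giving the skipped (1E,4E)-diene.

**Compound list**
1 | geranyl acetate, (2E)-3,7-dimethylocta-2,6-dien-1-yl acetate | CC(C)=CCC/C(C)=C/COC(C)=O | starting material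
2 | (2E,6E)-3,7-dimethyl-8-oxoocta-2,6-dien-1-yl acetate | O=C/C(C)=C/CC/C(C)=C/COC(C)=O | intermediate
3 | (2E,6E)-3,7-dimethylnona-2,6,8-trien-1-yl acetate | C=C/C(C)=C/CC/C(C)=C/COC(C)=O | intermediate
4 | (2E)-5-[(2R,3R)-3-ethenyl-3-methyloxiran-2-yl]-3-methylpent-2-en-1-yl acetate | C=C[C@@]1(C)O[C@@H]1CC/C(C)=C/COC(C)=O | intermediate
5 | (2E)-5-[(2R,3R)-3-ethenyl-3-methyloxiran-2-yl]-3-methylpent-2-en-1-ol | C=C[C@@]1(C)O[C@@H]1CC/C(C)=C/CO | intermediate
6 | 9-{2-[(2R,3R)-3-[(3E)-5-(9-borabicyclo[3.3.1]nonan-9-yloxy)-3-methylpent-3-en-1-yl]-2-methyloxiran-2-yl]ethyl}-9-borabicyclo[3.3.1]nonane | C(C[C@@]1(C)O[C@@H]1CC/C(C)=C/COB1C2CCCC1CCC2)B1C2CCCC1CCC2 | intermediate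
7 | 3-[(2R,3R)-3-[(3E)-5-hydroxy-3-methylpent-3-en-1-yl]-2-methyloxiran-2-yl]propanoic acid | OC(=O)CC[C@@]1(C)O[C@@H]1CC/C(C)=C/CO | intermediate
8 | (5S)-5-[(1R,4E)-1,6-dihydroxy-4-methylhex-4-en-1-yl]-5-methyloxolan-2-one | O[C@H](CC/C(C)=C/CO)[C@]1(C)CCC(=O)O1 | intermediate
9 | (5S)-5-[(1R)-1-hydroxy-3-[(2S,3S)-3-(hydroxymethyl)-2-methyloxiran-2-yl]propyl]-5-methyloxolan-2-one | O[C@H](CC[C@]1(C)O[C@H]1CO)[C@]2(C)CCC(=O)O2 | intermediate
10 | (5S)-5-[(2R,5R)-5-[(1S)-1,2-dihydroxyethyl]-5-methyloxolan-2-yl]-5-methyloxolan-2-one | OC[C@H](O)[C@@]1(C)CC[C@H]([C@]2(C)CCC(=O)O2)O1 | intermediate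
11 | (2R,5R)-2-methyl-5-[(2S)-2-methyl-5-oxooxolan-2-yl]oxolane-2-carbaldehyde | O=C[C@@]1(C)CC[C@H]([C@]2(C)CCC(=O)O2)O1 | intermediate
12 | (5S)-5-[(2R,5R)-5-ethynyl-5-methyloxolan-2-yl]-5-methyloxolan-2-one | C#C[C@@]1(C)CC[C@H]([C@]2(C)CCC(=O)O2)O1 | intermediate
13 | 3-bromofuran | Brc1ccoc1 | starting material
14 | 5-bromo-2-methylpent-2-ene | CC(C)=CCCBr | starting material
15 | (4-methylpent-3-en-1-yl)magnesium bromide | CC(C)=CCC[Mg]Br | intermediate
16 | 3-(4-methylpent-3-en-1-yl)furan (perillene) | CC(C)=CCCc1ccoc1 | intermediate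
17 | (2E)-5-(furan-3-yl)-2-methylpent-2-en-1-ol | OC/C(C)=C/CCc1ccoc1 | intermediate
18 | (2E)-5-(furan-3-yl)-2-methylpent-2-en-1-yl methanesulfonate | CS(=O)(=O)OC/C(C)=C/CCc1ccoc1 | intermediate
19 | 3-[(3E)-5-chloro-4-methylpent-3-en-1-yl]furan | ClC/C(C)=C/CCc1ccoc1 | intermediate
20 | chlorobis(cyclopentadienyl)[(E)-2-{(2R,5R)-2-methyl-5-[(2S)-2-methyl-5-oxooxolan-2-yl]oxolan-2-yl}ethenyl]zirconium (cyclopentadienyl rings drawn σ-bonded) | Cl[Zr](C1C=CC=C1)(C1C=CC=C1)/C=C/[C@@]1(C)CC[C@H]([C@]2(C)CCC(=O)O2)O1 | intermediate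
21 | (5S)-5-methyl-5-[(2R,5R)-5-methyl-5-[(1E,4E)-7-(furan-3-yl)-4-methylhepta-1,4-dien-1-yl]oxolan-2-yl]oxolan-2-one | C/C(=C\CCc1ccoc1)C/C=C/[C@@]1(C)CC[C@H]([C@]2(C)CCC(=O)O2)O1 | target

**Step count and risks**
Total step count: 12. Longest linear sequence: 9 steps (steps 1 to 8 and step 12, from geranyl acetate); the side chain takes steps 9 to 11.

Steps most likely to fail:

Step 5. The borane may reduce the vinyl epoxide by conjugate hydride delivery instead of hydroborating the vinyl group, or the borate may attack the oxirane before the alkyl group reaches copper. The fallback sets out from 1 and comes back at 8, building the two lactone bonds in separate classical steps. Catalytic SeO2/t-BuOOH oxidation of 1 would give (2E,6E)-8-hydroxy-3,7-dimethylocta-2,6-dien-1-yl acetate F1. Appel bromination (CBr4, PPh3, CH2Cl2, 0 °C) would give (2E,6E)-8-bromo-3,7-dimethylocta-2,6-dien-1-yl acetate F2. Alkylation of the lithium enolate of tert-butyl acetate (LDA, THF/DMPU, −78 °C) would give tert-butyl (4E,8E)-10-acetoxy-4,8-dimethyldeca-4,8-dienoate F3. Shi epoxidation as in step 3 would give tert-butyl 3-[(2R,3R)-3-[(3E)-5-acetoxy-3-methylpent-3-en-1-yl]-2-methyloxiran-2-yl]propanoate F4. CSA in CH2Cl2 would let the ester carbonyl oxygen open the oxirane (5-exo, inversion) with loss of the tert-butyl group, giving (2E,6R)-6-hydroxy-3-methyl-6-[(2S)-2-methyl-5-oxooxolan-2-yl]hex-2-en-1-yl acetate F5. K2CO3/MeOH would then give 8.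

Step 12. The zirconium hydride may reduce the lactone, or the allyl fragment may lose its (E)-geometry or couple at the wrong terminus. The fallback sets out from 12 and comes back at 21, replacing the hydride-based one-pot sequence by an isolable tin donor. Palladium-catalysed hydrostannation (Bu3SnH, PdCl2(PPh3)2, THF, 0 °C) would give (5S)-5-methyl-5-[(2R,5R)-5-methyl-5-[(E)-2-(tributylstannyl)ethenyl]oxolan-2-yl]oxolan-2-one F6, which would be purified and joined to 19 by Stille coupling (Pd2(dba)3, AsPh3, THF, 50 °C).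

Step 10. The peroxide/selenium system may degrade the electron-rich furan or over-oxidise the alcohol to the enal. The fallback sets out from 14 and comes back at 17, carrying out the allylic oxidation before the furan is present. SeO2/t-BuOOH oxidation of 14 would give (2E)-5-bromo-2-methylpent-2-en-1-ol F7. TBSCl/imidazole would give {[(2E)-5-bromo-2-methylpent-2-en-1-yl]oxy}(tert-butyl)dimethylsilane F8. Zinc insertion (Zn, LiCl, THF, 50 °C) would give {(3E)-5-[(tert-butyldimethylsilyl)oxy]-4-methylpent-3-en-1-yl}zinc bromide F9. Negishi coupling with 13 (Pd(OAc)2, SPhos, THF) would give tert-butyl{[(2E)-5-(furan-3-yl)-2-methylpent-2-en-1-yl]oxy}dimethylsilane F10, and TBAF would release 17.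

**Further compounds**
F1 | step 5 | (2E,6E)-8-hydroxy-3,7-dimethylocta-2,6-dien-1-yl acetate | OC/C(C)=C/CC/C(C)=C/COC(C)=O
F2 | step 5 | (2E,6E)-8-bromo-3,7-dimethylocta-2,6-dien-1-yl acetate | BrC/C(C)=C/CC/C(C)=C/COC(C)=O
F3 | step 5 | tert-butyl (4E,8E)-10-acetoxy-4,8-dimethyldeca-4,8-dienoate | CC(C)(C)OC(=O)CC/C(C)=C/CC/C(C)=C/COC(C)=O
F4 | step 5 | tert-butyl 3-[(2R,3R)-3-[(3E)-5-acetoxy-3-methylpent-3-en-1-yl]-2-methyloxiran-2-yl]propanoate | CC(C)(C)OC(=O)CC[C@@]1(C)O[C@@H]1CC/C(C)=C/COC(C)=O
F5 | step 5 | (2E,6R)-6-hydroxy-3-methyl-6-[(2S)-2-methyl-5-oxooxolan-2-yl]hex-2-en-1-yl acetate | O[C@H](CC/C(C)=C/COC(C)=O)[C@]1(C)CCC(=O)O1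
F6 | step 12 | (5S)-5-methyl-5-[(2R,5R)-5-methyl-5-[(E)-2-(tributylstannyl)ethenyl]oxolan-2-yl]oxolan-2-one | CCCC[Sn](CCCC)(CCCC)/C=C/[C@@]1(C)CC[C@H]([C@]2(C)CCC(=O)O2)O1
F7 | step 10 | (2E)-5-bromo-2-methylpent-2-en-1-ol | OC/C(C)=C/CCBr
F8 | step 10 | {[(2E)-5-bromo-2-methylpent-2-en-1-yl]oxy}(tert-butyl)dimethylsilane | CC(C)(C)[Si](C)(C)OC/C(C)=C/CCBr
F9 | step 10 | {(3E)-5-[(tert-butyldimethylsilyl)oxy]-4-methylpent-3-en-1-yl}zinc bromide | CC(C)(C)[Si](C)(C)OC/C(C)=C/CC[Zn]Br
F10 | step 10 | tert-butyl{[(2E)-5-(furan-3-yl)-2-methylpent-2-en-1-yl]oxy}dimethylsilane | CC(C)(C)[Si](C)(C)OC/C(C)=C/CCc1ccoc1
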